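**Retrosynthetic overview**
Ring A of the benzophenone carries six substituents. C3(prenyl)–C4(OMe) and C5(prenyl)–C6(OMe) are the same two-carbon unit occurring twice, beside the single free C2–OH, so both pairs are traced to one alkyne, MeO–C≡C–prenyl.
The C1–benzoyl bond is cut first (aryl anion plus Weinreb amide). This leaves a pentasubstituted phenol whose only ring C–H sits between two oxygen substituents.
The phenol is opened by a cyclobutenone/alkoxyalkyne benzannulation: C3–C4 come from the alkyne, and C2 (C=O), C5, C6 and C1 (CH2) come from 3-methoxy-2-prenylcyclobutenone.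
The cyclobutenone goes back to the same ynol ether and dichloroketene, and the ynol ether goes back to chloroacetaldehyde dimethyl acetal and prenyl bromide.
Ring order: the four-membered ring first, then ring A by benzannulation. Phenyl ring B arrives preformed in the last C–C bond formation.
Key step: step 4

Remark: prenyl stands for 3-methylbut-2-en-1-yl. The target has no stereocentre and no stereogenic double bond, so no stereocontrol is required.

**Step 1**
Reactants: 1 chloroacetaldehyde dimethyl acetal; 2 prenyl bromide
Product: 4 1-methoxy-5-methylhex-4-en-1-yne, via sodium methoxyacetylide 3 (not isolated)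
Conditions: NaNH2 (3.0 equiv, acetal in slight excess), liq. NH3, −33 °C; then 2 in Et2O, −78 → −33 °C; NH3 off, H2O/pentane
Reagents that add atoms: none
Why: Three equivalents of NaNH2 remove methanol and HCl from the chloroacetal and metalate the alkyne terminus (alkoxyacetylide synthesis by double β-elimination), the acetylide carbon then displaces the primary allylic bromide by SN2 alkylation, and keeping the amide as the limiting reagent should prevent base-induced isomerisation of the skipped enyne.

**Step 2**
Reactants: 4 1-methoxy-5-methylhex-4-en-1-yne; 5 trichloroacetyl chloride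
Product: 7 4,4-dichloro-3-methoxy-2-prenylcyclobut-2-en-1-one, via dichloroketene 6 (not isolated)
Conditions: 5 (1.0 equiv, slow addition), zinc-copper couple, Et2O/DME, 0 °C → rt
Reagents that add atoms: none
Why: Zinc reduces the acid chloride to dichloroketene, whose carbonyl carbon is attacked by the alkyne carbon β to oxygen in a ketene-alkyne (2+2) cycloaddition, so CCl2 ends next to C–OMe; slow addition of a limiting amount of 5 favours the ynol ether over the far less nucleophilic trisubstituted olefin, and DME ties up ZnCl2.

**Step 3**
Reactants: 7 4,4-dichloro-3-methoxy-2-prenylcyclobut-2-en-1-one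
Product: 8 3-methoxy-2-prenylcyclobut-2-en-1-one
Conditions: Zn dust, AcOH, TMEDA, MeOH, 0 °C → rt
Reagents that add atoms: none
Why: Buffered zinc reduction of an α,α-dichloro ketone removes both chlorines through zinc enolates without touching the enone or the prenyl olefin, and methanol as solvent makes any alkoxy exchange at the vinylogous ester degenerate.

**Step 4**
Reactants: 8 3-methoxy-2-prenylcyclobut-2-en-1-one; 4 1-methoxy-5-methylhex-4-en-1-yne (second portion, 1.5 equiv)
Product: 13 3,5-dimethoxy-2,4-diprenylphenol, via vinylketene 9 (not isolated), via 4-vinylcyclobutenone 10 (not isolated), via dienylketene 11 (not isolated), via cyclohexadienone 12 (not isolated)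
Conditions: toluene (degassed), sealed tube, 110 → 145 °C
Reagents that add atoms: none
Why: Heating cleaves the C1–C4 bond of 8 in a conrotatory four-electron electrocyclic opening to vinylketene 9, which adds to the triple bond of 4 in a ketene-alkyne (2+2) cycloaddition to give 10; a second four-electron opening gives dienylketene 11, which cyclises to dienone 12 and tautomerises to the phenol. The closest known reaction type is the Danheiser benzannulation of a cyclobutenone with an alkoxyalkyne, and the 3-methoxy donor of 8 should only raise the temperature needed for the first opening. The transient four-membered ring of 10 closes in the (2+2) event (ketene carbonyl carbon to the prenyl-bearing alkyne carbon, ketene alpha carbon to the methoxy-bearing alkyne carbon), and ring A closes by a disrotatory six-electron electrocyclisation that joins the ketene carbon of 11 to the former CH2 carbon of 8. No stereocentre remains, because the quaternary carbon of 10 is racemic and becomes planar again in 11, and only the isomer of 11 with the ketene and methoxyvinyl groups cis can close while the other returns to 10. Two selectivities are required, a single orientation of the alkyne and attack on the triple bond rather than on a prenyl C=C; the oxygen lone pair of 4 supplies both by pushing electron density onto the carbon that carries the prenyl group, which should therefore attack the electrophilic ketene carbonyl carbon far faster than any olefin can. The methyl ynol ether has no β-hydrogen for retro-ene loss of an alkene, the one-carbon tether keeps the prenyl olefins out of reach of the ketene, and no acid is present that could cyclise or hydrate the side chains.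

**Step 5**
Reactants: 13 3,5-dimethoxy-2,4-diprenylphenol
Product: 15 1-(methoxymethoxy)-3,5-dimethoxy-2,4-diprenylbenzene, via sodium phenoxide 14 (not isolated)
Conditions: NaH, THF/DMF, 0 °C; MOMCl, 0 °C → rt
Reagents that add atoms: chloromethyl methyl ether (MOMCl), COCCl
Why: Williamson-type O-alkylation of the phenoxide with a highly reactive α-chloro ether masks the acidic OH under base only and installs the stronger of the two ortho-directing groups needed next.

**Step 6**
Reactants: 15 1-(methoxymethoxy)-3,5-dimethoxy-2,4-diprenylbenzene; 16 N-methoxy-N-methylbenzamide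
Product: 19 2-(methoxymethoxy)-4,6-dimethoxy-3,5-diprenylbenzophenone, via aryllithium 17 (not isolated), via lithium hemiaminal 18 (not isolated)
Conditions: n-BuLi (1.1 equiv), THF, −20 → 0 °C; 16, −78 °C → rt; H2O
Reagents that add atoms: none
Why: In this directed ortho metalation the sole ring C–H lies between OMOM and OMe, whose cooperative coordination of lithium should make it kinetically much more acidic than the benzylic-allylic CH2 groups, and the aryllithium adds only once because the chelated tetrahedral adduct survives until the quench (Weinreb ketone synthesis).

**Step 7**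
Reactants: 19 2-(methoxymethoxy)-4,6-dimethoxy-3,5-diprenylbenzophenone
Product: 20 2-hydroxy-4,6-dimethoxy-3,5-diprenylbenzophenone (target)
Conditions: HCl (cat.), MeOH, rt → 40 °C
Reagents that add atoms: none
Why: Acid-catalysed acetal exchange with methanol removes the MOM group, which is especially labile when crowded between a prenyl group and an ortho carbonyl, and the freed OH is held in a hydrogen bond to the ketone, so dilute acid should not trigger chroman formation with the neighbouring prenyl olefin.

**Compound list**
1 | chloroacetaldehyde dimethyl acetal | COC(CCl)OC | starting material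
2 | prenyl bromide (1-bromo-3-methylbut-2-ene) | CC(C)=CCBr | starting material
3 | sodium methoxyacetylide | [Na+].[C-]#COC | intermediate
4 | 1-methoxy-5-methylhex-4-en-1-yne | COC#CCC=C(C)C | intermediate
5 | trichloroacetyl chloride | O=C(Cl)C(Cl)(Cl)Cl | starting material
6 | dichloroketene | ClC(Cl)=C=O | intermediate
7 | 4,4-dichloro-3-methoxy-2-prenylcyclobut-2-en-1-one | COC1=C(CC=C(C)C)C(=O)C1(Cl)Cl | intermediate
8 | 3-methoxy-2-prenylcyclobut-2-en-1-one | COC1=C(CC=C(C)C)C(=O)C1 | intermediate
9 | vinylketene, 3-methoxy-2-prenylbuta-1,3-dien-1-one | C=C(OC)C(CC=C(C)C)=C=O | intermediate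
10 | (±)-3-methoxy-4-(1-methoxyvinyl)-2,4-diprenylcyclobut-2-en-1-one | C=C(OC)C1(CC=C(C)C)C(=O)C(CC=C(C)C)=C1OC | intermediate
11 | dienylketene, 3,5-dimethoxy-2,4-diprenylhexa-1,3,5-trien-1-one (ketene and methoxyvinyl groups cis on the central C=C) | O=C=C(CC=C(C)C)/C(OC)=C(CC=C(C)C)\C(OC)=C | intermediate
12 | 3,5-dimethoxy-2,4-diprenylcyclohexa-2,4-dien-1-one | O=C1CC(OC)=C(CC=C(C)C)C(OC)=C1CC=C(C)C | intermediate
13 | 3,5-dimethoxy-2,4-diprenylphenol | Oc1cc(OC)c(CC=C(C)C)c(OC)c1CC=C(C)C | intermediate
14 | sodium 3,5-dimethoxy-2,4-diprenylphenoxide | [Na+].[O-]c1cc(OC)c(CC=C(C)C)c(OC)c1CC=C(C)C | intermediate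
15 | 1-(methoxymethoxy)-3,5-dimethoxy-2,4-diprenylbenzene | COCOc1cc(OC)c(CC=C(C)C)c(OC)c1CC=C(C)C | intermediate
16 | N-methoxy-N-methylbenzamide | CON(C)C(=O)c1ccccc1 | starting material
17 | 2-(methoxymethoxy)-4,6-dimethoxy-3,5-diprenylphenyllithium | [Li]c1c(OCOC)c(CC=C(C)C)c(OC)c(CC=C(C)C)c1OC | intermediate
18 | (±)-lithium alkoxide of the aryl(phenyl)(N-methoxy-N-methylamino)methanol adduct | [Li]OC(N(C)OC)(c1ccccc1)c1c(OCOC)c(CC=C(C)C)c(OC)c(CC=C(C)C)c1OC | intermediate
19 | 2-(methoxymethoxy)-4,6-dimethoxy-3,5-diprenylbenzophenone | COCOc1c(C(=O)c2ccccc2)c(OC)c(CC=C(C)C)c(OC)c1CC=C(C)C | intermediate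
20 | 2-hydroxy-4,6-dimethoxy-3,5-diprenylbenzophenone | COc1c(CC=C(C)C)c(O)c(C(=O)c2ccccc2)c(OC)c1CC=C(C)C | target

Total step count: 7.
Longest linear sequence: 7 steps, from 1 through 4, 7, 8, 13, 15 and 19 to 20. Compound 4 is drawn on twice from one batch.

**Steps most likely to fail**

**Step 4.**
- Risk: the vinylogous-ester resonance of 8 may keep the four-membered ring closed up to temperatures at which the ynol ether is lost by oligomerisation. The ketene may also be consumed by O-acylation of phenol already formed.
- Fallback: it keeps the ketene/ynol ether union but makes the ketene without any ring opening. It sets out from 2 (and uses 4) and comes back to the route at 13.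
- Methyl acetoacetate would be C-alkylated with 2 (NaOMe, MeOH) to (±)-methyl 2-acetyl-5-methylhex-4-enoate F1.
- Trimethyl orthoformate with catalytic p-TsOH in MeOH, followed by thermal loss of methanol, would give methyl (E)-3-methoxy-2-prenylbut-2-enoate F2. Either alkene geometry serves.
- Saponification (LiOH, aqueous MeOH, careful acidification) would give (E)-3-methoxy-2-prenylbut-2-enoic acid F3.
- 1-Chloro-N,N,2-trimethylpropenylamine in CH2Cl2 would convert this acid under neutral conditions into (E)-3-methoxy-2-prenylbut-2-enoyl chloride F4.
- 1,4-Dehydrochlorination of F4 with Et3N at room temperature in the presence of 4 generates the same vinylketene 9. This is trapped as 10, and moderate heating in toluene carries 10 on to 13.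

**Step 2.**
- Risk: dichloroketene may also add to the prenyl olefin, and ZnCl2 or traces of HCl may promote hydration or oligomerisation of the ynol ether.
- Fallback: it sets out from 4 and comes back at 8, so steps 2 and 3 merge into one step.
- Ketene F5, made by cracking diketene, would be passed into a CH2Cl2 solution of 4 at 0 °C.
- The parent ketene adds to ynol ethers with the same orientation but does not react with unactivated olefins. No zinc salt is present and no dechlorination is needed.

**Step 6.**
- Risk: lateral deprotonation at the benzylic-allylic CH2 groups may compete with ring metalation, and the aryllithium with two ortho substituents may add sluggishly to the amide.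
- Fallback: it avoids organolithium chemistry and the MOM group altogether. It sets out from 13 and comes back at 20.
- Ortho-selective magnesium-mediated formylation (MgCl2, Et3N, paraformaldehyde, MeCN, reflux; Casnati–Skattebøl reaction) at the only free ortho position would give 2-hydroxy-4,6-dimethoxy-3,5-diprenylbenzaldehyde F6.
- PhMgBr (2.2 equiv, THF, 0 °C) would give (±)-2-[hydroxy(phenyl)methyl]-3,5-dimethoxy-4,6-diprenylphenol F7.
- Benzylic oxidation with MnO2 in CH2Cl2 would remove the transient stereocentre and deliver 20.

**Further compounds**
F1 | step 4 | (±)-methyl 2-acetyl-5-methylhex-4-enoate | COC(=O)C(CC=C(C)C)C(C)=O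
F2 | step 4 | methyl (E)-3-methoxy-2-prenylbut-2-enoate | COC(=O)/C(CC=C(C)C)=C(/OC)C
F3 | step 4 | (E)-3-methoxy-2-prenylbut-2-enoic acid | OC(=O)/C(CC=C(C)C)=C(/OC)C
F4 | step 4 | (E)-3-methoxy-2-prenylbut-2-enoyl chloride | ClC(=O)/C(CC=C(C)C)=C(/OC)C
F5 | step 2 | ketene | C=C=O
F6 | step 6 | 2-hydroxy-4,6-dimethoxy-3,5-diprenylbenzaldehyde | O=Cc1c(O)c(CC=C(C)C)c(OC)c(CC=C(C)C)c1OC
F7 | step 6 | (±)-2-[hydroxy(phenyl)methyl]-3,5-dimethoxy-4,6-diprenylphenol | OC(c1ccccc1)c1c(O)c(CC=C(C)C)c(OC)c(CC=C(C)C)c1OC
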